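**Plan**

Ring names: A/C is the upper benzopyran (O1, C2, C3, C4, C4a, C8a), B the 2-hydroxy-4-methoxyphenyl group on C3, E the central arene (E1 bonded to C3', E5 bonded to C4), D/F the lower benzopyran (O1', C2', C3', C4', C4a', C8a').
Retrosynthesis: ring F is opened at O1'–C2', C2' is taken off C3' so that a C–B bond stands in its place, and C3'–E1 and C4'–C4a' are cut together. This works because C3' carries ring E and its neighbour C4' is a CH2 on ring D, so C3'–C4' is a vinyl unit lying between two arenes. Ring C is cut at O1–C2 and C3–C4 (o-quinone methide plus arylacetaldehyde) and at C4–C4a (phenol plus aldehyde).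
Forward: rings A and E are joined, ring C is closed by amine-catalysed annulation and its lactol reduced. The ring E bromide, the vinylboronic ester and the ring D triflate are then merged in one conjunctive coupling. One-carbon homologation, oxidation and Mitsunobu closure build ring F, and hydrogenolysis frees the four phenols.
Stereochemistry: C3/C4 (3R,4S, trans) come from enamine catalysis with a prolinol silyl ether. C3' (R) comes from the chiral ferrocenyl diphosphine on palladium and is carried with retention through the boron-to-carbon shift.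

Key step: step 12

Assumption: the sense of induction of the two chiral catalysts is taken from the usual models ((R)-prolinol silyl ether for the (3R,4S) lactol, (Sp,Sp)-MandyPhos for the (R)-boronate); should a model run show the opposite sense, the mirror-image catalyst is used with no other change.

Abbreviation used in names: ArE = 2-benzyloxy-4-methoxy-5-[(3R,4S)-7-benzyloxy-3-(2-benzyloxy-4-methoxyphenyl)chroman-4-yl]phenyl.

**Route**

Step 1
Reactants: 1 4-hydroxy-2-methoxybenzaldehyde
Product: 2 5-bromo-4-hydroxy-2-methoxybenzaldehyde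
Conditions: Br2 (1.0 equiv), AcOH, rt
Reagents that add atoms: bromine, BrBr
Why: Electrophilic aromatic bromination should go to C5, the only unhindered carbon that is ortho to the hydroxyl and para to the methoxy group, since C3 is wedged between two oxygens and C6 lies next to the deactivating formyl group.

Step 2
Reactants: 2 5-bromo-4-hydroxy-2-methoxybenzaldehyde
Product: 3 4-benzyloxy-5-bromo-2-methoxybenzaldehyde
Conditions: BnBr, K2CO3, DMF, rt
Reagents that add atoms: benzyl bromide, BrCc1ccccc1
Why: Williamson ether synthesis on the acidic para-formyl phenol is routine and gives a protecting group that survives organolithium, Lewis acid and peroxide steps and leaves only at the end.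

Step 3
Reactants: 3 4-benzyloxy-5-bromo-2-methoxybenzaldehyde; 4 3-(benzyloxy)phenol
Product: 6 5-benzyloxy-2-[(4-benzyloxy-5-bromo-2-methoxyphenyl)(hydroxy)methyl]phenol (racemic), via benzodioxaborin 5 (not isolated)
Conditions: PhB(OH)2 (1.1 equiv), EtCO2H (cat.), toluene, reflux, Dean–Stark; then 30% H2O2, THF, 0 °C to rt
Reagents that add atoms: none
Why: Phenylboronic acid binds phenol and aldehyde in one mixed boronate so that the Friedel–Crafts-type hydroxyalkylation occurs only ortho to the phenolic oxygen and at the less hindered ortho carbon para to the benzyloxy group (boron-templated ortho-hydroxyalkylation), and peroxide then cleaves the boron from benzodioxaborin 5 to release the diol.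

Step 4
Reactants: 6 5-benzyloxy-2-[(4-benzyloxy-5-bromo-2-methoxyphenyl)(hydroxy)methyl]phenol
Product: 7 5-benzyloxy-2-[(4-benzyloxy-5-bromo-2-methoxyphenyl)(4-methylbenzenesulfonyl)methyl]phenol (racemic)
Conditions: 4-MeC6H4SO2H, CH2Cl2, rt
Reagents that add atoms: 4-methylbenzenesulfinic acid, Cc1ccc(S(=O)O)cc1
Why: The doubly donor-stabilised benzhydryl cation formed by acid-induced loss of water is trapped at sulfur by the sulfinate (SN1-type sulfone formation), giving a storable precursor from which the o-quinone methide can later be released by base alone.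

Step 5
Reactants: 8 2-hydroxy-4-methoxybenzaldehyde
Product: 9 2-benzyloxy-4-methoxybenzaldehyde
Conditions: BnBr, K2CO3, DMF, 60 °C
Reagents that add atoms: benzyl bromide, BrCc1ccccc1
Why: Williamson ether synthesis, with gentle heating to break the hydrogen bond between the ortho hydroxyl and the formyl group.

Step 6
Reactants: 9 2-benzyloxy-4-methoxybenzaldehyde
Product: 11 2-(2-benzyloxy-4-methoxyphenyl)acetaldehyde, via enol ether 10 (not isolated)
Conditions: Ph3P(CH2OMe)Cl, KOtBu, THF, 0 °C to rt; then 2 M HCl, THF, rt; used at once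
Reagents that add atoms: (methoxymethyl)triphenylphosphonium chloride, COC[P+](c1ccccc1)(c1ccccc1)c1ccccc1.[Cl-]; water, O
Why: Wittig methoxymethylenation followed by hydrolysis of the enol ether is the standard one-carbon homologation of an aryl aldehyde to an arylacetaldehyde, and the benzyl ether is inert to both stages.

Step 7
Reactants: 7 5-benzyloxy-2-[(4-benzyloxy-5-bromo-2-methoxyphenyl)(4-methylbenzenesulfonyl)methyl]phenol; 11 2-(2-benzyloxy-4-methoxyphenyl)acetaldehyde
Product: 13 (3R,4S)-7-benzyloxy-3-(2-benzyloxy-4-methoxyphenyl)-4-(4-benzyloxy-5-bromo-2-methoxyphenyl)chroman-2-ol (both C2 epimers), via o-quinone methide 12 (not isolated)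
Conditions: aq. Na2CO3, CH2Cl2, rt, phases separated and organic layer dried; then 11 (1.5 equiv), (R)-2-[diphenyl(trimethylsilyloxy)methyl]pyrrolidine (20 mol %), PhCO2H (20 mol %), CH2Cl2, 0 °C
Reagents that add atoms: none
Why: Base-induced loss of sulfinate gives the push–pull-stabilised o-quinone methide 12, the (E)-enamine of 11 adds to its methide carbon through the face left open by the diphenyl(silyloxy)methyl group and the phenoxide then closes onto the iminium carbon (formal oxa-[4+2] annulation under enamine catalysis), so that the catalyst sets C3 and C4 together in the trans arrangement while C2 remains an epimeric lactol carbon that is removed in step 8.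

Step 8
Reactants: 13 (3R,4S)-7-benzyloxy-3-(2-benzyloxy-4-methoxyphenyl)-4-(4-benzyloxy-5-bromo-2-methoxyphenyl)chroman-2-ol
Product: 14 (3R,4S)-7-benzyloxy-3-(2-benzyloxy-4-methoxyphenyl)-4-(4-benzyloxy-5-bromo-2-methoxyphenyl)chroman
Conditions: Et3SiH, BF3·OEt2, CH2Cl2, −78 to −20 °C
Reagents that add atoms: none
Why: Ionic hydrogenation of the lactol (oxocarbenium formation, then hydride transfer from silicon) removes the C2 hydroxyl without touching C4, and the trans C3/C4 arrangement is also the more stable one, so reversible enolisation at C3 cannot erode it.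

Step 9
Reactants: 15 4-benzyloxy-2-hydroxybenzaldehyde
Product: 16 4-benzyloxy-2-(methoxymethoxy)benzaldehyde
Conditions: MOMCl, K2CO3, acetone, rt
Reagents that add atoms: chloromethyl methyl ether, COCCl
Why: O-Alkylation of the phenoxide with the chloromethyl ether gives an acetal that can later be cleaved by acid in the presence of the benzyl ethers, which is what allows only the ring D oxygen to be freed for ring closure.

Step 10
Reactants: 16 4-benzyloxy-2-(methoxymethoxy)benzaldehyde
Product: 18 4-benzyloxy-2-(methoxymethoxy)phenol, via aryl formate 17 (not isolated)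
Conditions: mCPBA, CH2Cl2, 0 °C to rt; then K2CO3 (cat.), MeOH, rt
Reagents that add atoms: 3-chloroperoxybenzoic acid, O=C(OO)c1cccc(Cl)c1
Why: In the Baeyer–Villiger (Dakin-type) oxidation the electron-rich dialkoxyaryl group migrates in preference to hydrogen, and methanolysis of the resulting formate 17 frees the phenol.

Step 11
Reactants: 18 4-benzyloxy-2-(methoxymethoxy)phenol
Product: 19 4-benzyloxy-2-(methoxymethoxy)phenyl trifluoromethanesulfonate
Conditions: Tf2O, pyridine, CH2Cl2, 0 °C
Reagents that add atoms: trifluoromethanesulfonic anhydride, O=S(=O)(OS(=O)(=O)C(F)(F)F)C(F)(F)F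
Why: Sulfonylation of the phenol under pyridine buffering gives the halide-free electrophile that the conjunctive coupling requires, and the acetal is stable to these conditions.

Step 12
Reactants: 14 (3R,4S)-7-benzyloxy-3-(2-benzyloxy-4-methoxyphenyl)-4-(4-benzyloxy-5-bromo-2-methoxyphenyl)chroman; 20 vinylboronic acid pinacol ester; 19 4-benzyloxy-2-(methoxymethoxy)phenyl trifluoromethanesulfonate
Product: 23 2-[(1R)-1-ArE-2-[4-benzyloxy-2-(methoxymethoxy)phenyl]ethyl]-4,4,5,5-tetramethyl-1,3,2-dioxaborolane, via aryllithium 21 (not isolated), via boron ate complex 22 (not isolated)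
Conditions: t-BuLi (2.0 equiv), THF, −78 °C; 20, −78 °C to rt; then 19, Pd(OAc)2 (3 mol %), (Sp,Sp)-1,1'-bis(diphenylphosphino)-2,2'-bis[(R)-(dimethylamino)(phenyl)methyl]ferrocene (MandyPhos, 3.6 mol %), NaOTf, THF, 60 °C
Reagents that add atoms: none
Why: Bromine–lithium exchange gives aryllithium 21, which adds to the boron of 20 to form the four-coordinate ate complex 22; oxidative addition of 19 to zerovalent palladium gives a cationic arylpalladium triflate (divalent palladium) that binds the vinyl group of 22 and triggers a 1,2-shift of ring E from boron to the α-carbon anti to the metal, after which reductive elimination joins the β-carbon to ring D and returns zerovalent palladium. The closest known reaction type is the enantioselective palladium-catalysed conjunctive cross-coupling of aryllithium-derived vinylboron ate complexes with aryl triflates. No ring closes; the step forms C3'–E1, C4'–C4a' and one stereocentre. The (R) configuration at the boron-bearing carbon is set by the chiral diphosphine on palladium, which selects the alkene face that is activated, the distant C3 and C4 centres being expected to have little influence. The step needs the metallate shift to outrun direct transmetallation of the aryl or vinyl group (Suzuki-type coupling) and β-hydride loss; the triflate counter-ion, kept free of bromide by NaOTf, keeps palladium cationic and π-acidic, and the pinacol ligand slows direct transfer from boron.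

Step 13
Reactants: 23 2-[(1R)-1-ArE-2-[4-benzyloxy-2-(methoxymethoxy)phenyl]ethyl]-4,4,5,5-tetramethyl-1,3,2-dioxaborolane
Product: 25 (2R)-2-ArE-3-[4-benzyloxy-2-(methoxymethoxy)phenyl]propan-1-ol, via primary boronate 24 (not isolated)
Conditions: BrCH2Cl, n-BuLi, THF, −78 °C to rt; then 3 M NaOH, 30% H2O2, 0 °C to rt
Reagents that add atoms: bromochloromethane, ClCBr; hydrogen peroxide, OO
Why: In the Matteson homologation chloromethyllithium made in the flask adds to boron and the benzylic carbon migrates to the CH2 with retention as chloride leaves, so the stereocentre is kept while the future C2' is inserted, and alkaline peroxide then turns the primary C–B bond of 24 into C–OH.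

Step 14
Reactants: 25 (2R)-2-ArE-3-[4-benzyloxy-2-(methoxymethoxy)phenyl]propan-1-ol
Product: 26 5-benzyloxy-2-[(2R)-2-ArE-3-hydroxypropyl]phenol
Conditions: conc. HCl (cat.), MeOH/THF, 45 °C
Reagents that add atoms: none
Why: Acid-catalysed acetal exchange with methanol removes the methoxymethyl group alone, as benzyl ethers, the primary alcohol and the diarylmethine C4 have no acid-labile bond under these conditions.

Step 15
Reactants: 26 5-benzyloxy-2-[(2R)-2-ArE-3-hydroxypropyl]phenol
Product: 27 (3R,4S)-7-benzyloxy-3-(2-benzyloxy-4-methoxyphenyl)-4-{4-benzyloxy-5-[(3R)-7-benzyloxychroman-3-yl]-2-methoxyphenyl}chroman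
Conditions: PPh3, DIAD, THF, 0 °C to rt
Reagents that add atoms: none
Why: Intramolecular Mitsunobu etherification activates the primary alcohol and the only free phenol (ring D) displaces it in a 6-exo-tet closure of ring F that does not involve C3', while the benzyl group on the ring E oxygen blocks the competing five-membered closure.

Step 16
Reactants: 27 (3R,4S)-7-benzyloxy-3-(2-benzyloxy-4-methoxyphenyl)-4-{4-benzyloxy-5-[(3R)-7-benzyloxychroman-3-yl]-2-methoxyphenyl}chroman
Product: 28 (3R,4S)-3-(2-hydroxy-4-methoxyphenyl)-4-{4-hydroxy-5-[(3R)-7-hydroxychroman-3-yl]-2-methoxyphenyl}chroman-7-ol (CNP0152030.2)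
Conditions: H2 (1 atm), Pd/C, EtOAc/MeOH, rt
Reagents that add atoms: none
Why: Catalytic hydrogenolysis cleaves the four aryl benzyl ethers, whereas the pyran C–O bonds are not benzylic at carbon and the methyl ethers and all three stereocentres are untouched.

**Compound list**

1 | 4-hydroxy-2-methoxybenzaldehyde | COc1cc(O)ccc1C=O | starting material
2 | 5-bromo-4-hydroxy-2-methoxybenzaldehyde | COc1cc(O)c(Br)cc1C=O | intermediate
3 | 4-benzyloxy-5-bromo-2-methoxybenzaldehyde | COc1cc(OCc2ccccc2)c(Br)cc1C=O | intermediate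
4 | 3-(benzyloxy)phenol | Oc1cccc(OCc2ccccc2)c1 | starting material
5 | 7-benzyloxy-4-(4-benzyloxy-5-bromo-2-methoxyphenyl)-2-phenyl-4H-1,3,2-benzodioxaborinine (racemic) | COc1cc(OCc2ccccc2)c(Br)cc1C1OB(c2ccccc2)Oc2cc(OCc3ccccc3)ccc21 | intermediate (not isolated)
6 | 5-benzyloxy-2-[(4-benzyloxy-5-bromo-2-methoxyphenyl)(hydroxy)methyl]phenol (racemic) | COc1cc(OCc2ccccc2)c(Br)cc1C(O)c1ccc(OCc2ccccc2)cc1O | intermediate
7 | 5-benzyloxy-2-[(4-benzyloxy-5-bromo-2-methoxyphenyl)(4-methylbenzenesulfonyl)methyl]phenol (racemic) | COc1cc(OCc2ccccc2)c(Br)cc1C(c1ccc(OCc2ccccc2)cc1O)S(=O)(=O)c1ccc(C)cc1 | intermediate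
8 | 2-hydroxy-4-methoxybenzaldehyde | COc1ccc(C=O)c(O)c1 | starting material
9 | 2-benzyloxy-4-methoxybenzaldehyde | COc1ccc(C=O)c(OCc2ccccc2)c1 | intermediate
10 | 2-benzyloxy-4-methoxy-1-(2-methoxyethenyl)benzene (E/Z mixture) | COC=Cc1ccc(OC)cc1OCc1ccccc1 | intermediate (not isolated)
11 | 2-(2-benzyloxy-4-methoxyphenyl)acetaldehyde | COc1ccc(CC=O)c(OCc2ccccc2)c1 | intermediate
12 | 3-benzyloxy-6-[(4-benzyloxy-5-bromo-2-methoxyphenyl)methylidene]cyclohexa-2,4-dien-1-one (o-quinone methide) | COc1cc(OCc2ccccc2)c(Br)cc1C=C1C=CC(OCc2ccccc2)=CC1=O | intermediate (not isolated)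
13 | (3R,4S)-7-benzyloxy-3-(2-benzyloxy-4-methoxyphenyl)-4-(4-benzyloxy-5-bromo-2-methoxyphenyl)chroman-2-ol (both C2 epimers) | COc1ccc([C@@H]2C(O)Oc3cc(OCc4ccccc4)ccc3[C@H]2c2cc(Br)c(OCc3ccccc3)cc2OC)c(OCc2ccccc2)c1 | intermediate
14 | (3R,4S)-7-benzyloxy-3-(2-benzyloxy-4-methoxyphenyl)-4-(4-benzyloxy-5-bromo-2-methoxyphenyl)chroman | COc1ccc([C@@H]2COc3cc(OCc4ccccc4)ccc3[C@H]2c2cc(Br)c(OCc3ccccc3)cc2OC)c(OCc2ccccc2)c1 | intermediate
15 | 4-benzyloxy-2-hydroxybenzaldehyde | O=Cc1ccc(OCc2ccccc2)cc1O | starting material
16 | 4-benzyloxy-2-(methoxymethoxy)benzaldehyde | COCOc1cc(OCc2ccccc2)ccc1C=O | intermediate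
17 | 4-benzyloxy-2-(methoxymethoxy)phenyl formate | COCOc1cc(OCc2ccccc2)ccc1OC=O | intermediate (not isolated)
18 | 4-benzyloxy-2-(methoxymethoxy)phenol | COCOc1cc(OCc2ccccc2)ccc1O | intermediate
19 | 4-benzyloxy-2-(methoxymethoxy)phenyl trifluoromethanesulfonate | COCOc1cc(OCc2ccccc2)ccc1OS(=O)(=O)C(F)(F)F | intermediate
20 | vinylboronic acid pinacol ester | C=CB1OC(C)(C)C(C)(C)O1 | starting material
21 | (3R,4S)-7-benzyloxy-3-(2-benzyloxy-4-methoxyphenyl)-4-(4-benzyloxy-5-lithio-2-methoxyphenyl)chroman (ArE–Li) | COc1ccc([C@@H]2COc3cc(OCc4ccccc4)ccc3[C@H]2c2cc([Li])c(OCc3ccccc3)cc2OC)c(OCc2ccccc2)c1 | intermediate (not isolated)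
22 | lithium ArE(ethenyl)(pinacolato)borate | COc1ccc([C@@H]2COc3cc(OCc4ccccc4)ccc3[C@H]2c2cc([B-]3(C=C)OC(C)(C)C(C)(C)O3)c(OCc3ccccc3)cc2OC)c(OCc2ccccc2)c1.[Li+] | intermediate (not isolated)
23 | 2-[(1R)-1-ArE-2-[4-benzyloxy-2-(methoxymethoxy)phenyl]ethyl]-4,4,5,5-tetramethyl-1,3,2-dioxaborolane | COc1ccc([C@@H]2COc3cc(OCc4ccccc4)ccc3[C@H]2c2cc([C@@H](Cc3ccc(OCc4ccccc4)cc3OCOC)B3OC(C)(C)C(C)(C)O3)c(OCc3ccccc3)cc2OC)c(OCc2ccccc2)c1 | intermediate
24 | 2-[(2R)-2-ArE-3-[4-benzyloxy-2-(methoxymethoxy)phenyl]propyl]-4,4,5,5-tetramethyl-1,3,2-dioxaborolane | COc1ccc([C@@H]2COc3cc(OCc4ccccc4)ccc3[C@H]2c2cc([C@@H](Cc3ccc(OCc4ccccc4)cc3OCOC)CB3OC(C)(C)C(C)(C)O3)c(OCc3ccccc3)cc2OC)c(OCc2ccccc2)c1 | intermediate (not isolated)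
25 | (2R)-2-ArE-3-[4-benzyloxy-2-(methoxymethoxy)phenyl]propan-1-ol | COc1ccc([C@@H]2COc3cc(OCc4ccccc4)ccc3[C@H]2c2cc([C@@H](Cc3ccc(OCc4ccccc4)cc3OCOC)CO)c(OCc3ccccc3)cc2OC)c(OCc2ccccc2)c1 | intermediate
26 | 5-benzyloxy-2-[(2R)-2-ArE-3-hydroxypropyl]phenol | COc1ccc([C@@H]2COc3cc(OCc4ccccc4)ccc3[C@H]2c2cc([C@@H](Cc3ccc(OCc4ccccc4)cc3O)CO)c(OCc3ccccc3)cc2OC)c(OCc2ccccc2)c1 | intermediate
27 | (3R,4S)-7-benzyloxy-3-(2-benzyloxy-4-methoxyphenyl)-4-{4-benzyloxy-5-[(3R)-7-benzyloxychroman-3-yl]-2-methoxyphenyl}chroman | COc1ccc([C@@H]2COc3cc(OCc4ccccc4)ccc3[C@H]2c2cc([C@@H]3COc4cc(OCc5ccccc5)ccc4C3)c(OCc3ccccc3)cc2OC)c(OCc2ccccc2)c1 | intermediate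
28 | (3R,4S)-3-(2-hydroxy-4-methoxyphenyl)-4-{4-hydroxy-5-[(3R)-7-hydroxychroman-3-yl]-2-methoxyphenyl}chroman-7-ol | COc1ccc([C@@H]2COc3cc(O)ccc3[C@H]2c2cc([C@@H]3COc4cc(O)ccc4C3)c(O)cc2OC)c(O)c1 | target

**Count and risks**

Total steps: 16. Longest linear sequence: 11 steps (steps 1, 2, 3, 4, 7, 8, 12, 13, 14, 15, 16).

Step 12 is the most exposed. The lithium of 21 sits next to a benzyloxy group and may be quenched by proton transfer from that benzylic CH2 (followed by Wittig-type rearrangement) before boron captures it. Bromide carried over from the exchange may also bind the cationic palladium intermediate, so that the 1,2-shift stalls and direct Suzuki-type coupling or no turnover results. The fallback sets out from bromide 14 and builds the ate complex from the other side. Miyaura borylation (B2pin2, PdCl2(dppf), KOAc, dioxane, 90 °C) should give the aryl pinacol boronate F1. Halide-free vinyllithium (from Sn(CH=CH2)4 and n-BuLi) is then added to F1 in THF at −78 °C, which forms ate complex 22 without passing through 21 and without any halide. The route is rejoined at 22, which is coupled with 19 under the same palladium/MandyPhos conditions to give 23.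

Step 7 may lose enantio- and diastereocontrol through an uncatalysed addition of the enol of 11 to the very electrophilic 12, through E/Z mixtures of the arylacetaldehyde enamine, or through dimerisation of 12 while it waits for the enamine. The fallback sets out from diol 6 (step 4 is then skipped) and aldehyde 11. A chiral BINOL-derived phosphoric acid, 3,3'-bis(2,4,6-triisopropylphenyl)-1,1'-binaphthyl-2,2'-diyl hydrogen phosphate (antipode chosen for the 4S series), in toluene at rt dehydrates 6 to 12 inside a hydrogen-bonded ion pair and directs the addition of the enol of 11. This is a known entry to 3,4-cis-diaryl chroman-2-ols and should give the cis lactol F2. Brief treatment with DBU in CH2Cl2 should epimerise C3 through the ring-opened hydroxy aldehyde to the more stable trans lactol 13, where the route is rejoined.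

Step 13 may suffer from incomplete capture of the hindered secondary benzylic boronate by the short-lived carbenoid, which decomposes if the cold bath warms before boron has trapped it, or from a second insertion into the primary boronate 24. The fallback sets out from 23 and introduces the carbon as a vinyl group. Zweifel olefination (vinylmagnesium bromide, THF; then I2, NaOMe, MeOH, −78 °C to rt) should replace boron with retention to give the terminal alkene F3. Oxidative cleavage (OsO4 cat., NaIO4, 2,6-lutidine, dioxane/H2O) should give the α-aryl aldehyde F4, which is reduced at once with NaBH4 in MeOH at 0 °C to limit epimerisation. The route is rejoined at alcohol 25.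

**Further compounds**

F1 | step 12 | (3R,4S)-7-benzyloxy-3-(2-benzyloxy-4-methoxyphenyl)-4-[4-benzyloxy-2-methoxy-5-(4,4,5,5-tetramethyl-1,3,2-dioxaborolan-2-yl)phenyl]chroman | COc1ccc([C@@H]2COc3cc(OCc4ccccc4)ccc3[C@H]2c2cc(B3OC(C)(C)C(C)(C)O3)c(OCc3ccccc3)cc2OC)c(OCc2ccccc2)c1
F2 | step 7 | (3S,4S)-7-benzyloxy-3-(2-benzyloxy-4-methoxyphenyl)-4-(4-benzyloxy-5-bromo-2-methoxyphenyl)chroman-2-ol (cis, both C2 epimers) | COc1ccc([C@H]2C(O)Oc3cc(OCc4ccccc4)ccc3[C@H]2c2cc(Br)c(OCc3ccccc3)cc2OC)c(OCc2ccccc2)c1
F3 | step 13 | (3S)-3-ArE-4-[4-benzyloxy-2-(methoxymethoxy)phenyl]but-1-ene (configuration as in 23) | COc1ccc([C@@H]2COc3cc(OCc4ccccc4)ccc3[C@H]2c2cc([C@@H](Cc3ccc(OCc4ccccc4)cc3OCOC)C=C)c(OCc3ccccc3)cc2OC)c(OCc2ccccc2)c1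
F4 | step 13 | (2R)-2-ArE-3-[4-benzyloxy-2-(methoxymethoxy)phenyl]propanal | COc1ccc([C@@H]2COc3cc(OCc4ccccc4)ccc3[C@H]2c2cc([C@@H](Cc3ccc(OCc4ccccc4)cc3OCOC)C=O)c(OCc3ccccc3)cc2OC)c(OCc2ccccc2)c1
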